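**Strategy.** The synthesis rests on cutting the C3–C4 bond of ring A, so that ring B (C5–C10) comes from (S)-carvone and the gem-dimethyl carbon C4 is the former isopropenyl carbon. The key step exploits this quaternary C4 next to the C5 ring-fusion carbon: protonation of the isopropenyl group gives the C4 cation, which is captured at the silicon-bearing C3 of a (Z)-vinylsilane on the C10 arm, closing ring A as a trans-decalin and leaving a 2-ene in one operation. Its precursor is 6-methylcarvone carrying a (Z)-3-(trimethylsilyl)allyl chain at the same carbon, trans to the isopropenyl group. Ring B is then oxygenated through a C9-to-C7 carbonyl transposition, and the dienyl chain is attached by a B-alkyl Suzuki coupling.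

Key step: step 5

Remark: bicyclic compounds carry labdane (drimane) numbering; the target belongs to the ent-labdane series, so ring faces are called syn or anti to the C10 methyl group, and 6-methylcarvone is used as its C6 epimer mixture.

**Step 1**
Reactants: 1 3-(trimethylsilyl)prop-2-yn-1-ol
Product: 2 (Z)-3-(trimethylsilyl)prop-2-en-1-ol
Conditions: H2 (1 atm), Ni(OAc)2·4H2O, NaBH4 (forms nickel boride, Ni2B), H2NCH2CH2NH2, EtOH, rt
Reagents that add atoms: none
Why: Alkyne semihydrogenation over amine-poisoned nickel boride should stop at the alkene and deliver both hydrogens to one face, which fixes the (Z) geometry that the ring closure needs.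

**Step 2**
Reactants: 2 (Z)-3-(trimethylsilyl)prop-2-en-1-ol
Product: 3 (Z)-3-bromo-1-(trimethylsilyl)prop-1-ene
Conditions: CBr4, PPh3, CH2Cl2, 0 °C
Reagents that add atoms: carbon tetrabromide, BrC(Br)(Br)Br
Why: The Appel reaction replaces the primary allylic hydroxyl by bromide under neutral conditions by direct displacement, so the (Z)-vinylsilane should stay intact.

**Step 3**
Reactants: 4 (S)-(+)-carvone; 5 iodomethane
Product: 7 (5S)-6-methylcarvone (C6 epimer mixture), via lithium enolate of carvone 6 (not isolated)
Conditions: LiN(iPr)2, THF, −78 °C; then 5, −78 → 0 °C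
Reagents that add atoms: none
Why: Kinetic deprotonation of the enone at the α′ methylene and C-methylation of the cross-conjugated enolate is standard enolate alkylation, and the C6 epimer mixture is harmless because that carbon is planarised again in step 4.

**Step 4**
Reactants: 7 (5S)-6-methylcarvone; 3 (Z)-3-bromo-1-(trimethylsilyl)prop-1-ene
Product: 9 (5R,6R)-2,6-dimethyl-5-(prop-1-en-2-yl)-6-[(2Z)-3-(trimethylsilyl)prop-2-en-1-yl]cyclohex-2-en-1-one, via lithium enolate of 6-methylcarvone 8 (not isolated)
Conditions: LiN(iPr)2, THF, −78 → 0 °C; then 3, DMPU, −78 °C → rt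
Reagents that add atoms: none
Why: In this enolate alkylation the tetrasubstituted enolate should be attacked by the allylic bromide on the face opposite the neighbouring isopropenyl group, which sets the quaternary carbon (future C10) with the silylallyl chain trans and the methyl cis to isopropenyl.

**Step 5**
Reactants: 9 (5R,6R)-2,6-dimethyl-5-(prop-1-en-2-yl)-6-[(2Z)-3-(trimethylsilyl)prop-2-en-1-yl]cyclohex-2-en-1-one
Product: 10 (4aR,8aR)-2,5,5,8a-tetramethyl-4a,5,8,8a-tetrahydronaphthalen-1(4H)-one (trans-fused 4,4,8,10-tetramethyldecalin-2,7-dien-9-one)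
Conditions: CF3CO2H, CH2Cl2, 0 °C
Reagents that add atoms: none
Why: Trifluoroacetic acid should protonate the 1,1-disubstituted isopropenyl group at its CH2 terminus to give the tertiary C4 cation, which is attacked by the silicon-bearing carbon C3 of the (Z)-vinylsilane; the resulting C2 cation is stabilised by the β C–Si bond and loses silicon to trifluoroacetate, leaving the 2-ene. The closest known reaction type is the vinylsilane-terminated cation–olefin cyclisation by ipso substitution, here started by alkene protonation. Ring A closes in a 6-endo mode with respect to the vinylsilane, through a chair-like arrangement in which the C4 cation and the C1 chain are both equatorial on ring B. No new stereocentre arises, because C4 carries two methyl groups; the trans ring fusion follows from the trans arrangement of the two arms fixed in step 4, and C5 is carried over from carvone. The step needs chemoselective protonation (only the isopropenyl group leads to a tertiary cation) and regioselective capture at C3, which are secured by the β-silicon effect, by the (Z) geometry (silicon cis to C1, so that substitution with retention gives a ring cis-alkene) and by six-membered ring formation.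

**Step 6**
Reactants: 10 trans-fused 4,4,8,10-tetramethyldecalin-2,7-dien-9-one
Product: 11 (4aR,8aR)-2,5,5,8a-tetramethyl-4a,5,6,7,8,8a-hexahydronaphthalen-1(4H)-one (the 7-en-9-one)
Conditions: H2 (3 atm), RhCl(PPh3)3 (cat.), benzene, rt
Reagents that add atoms: none
Why: Homogeneous hydrogenation with RhCl(PPh3)3 should saturate the cis-disubstituted 2-ene and leave the trisubstituted conjugated 7-ene untouched, the selectivity known from the reduction of the isopropenyl group of carvone.

**Step 7**
Reactants: 11 the 7-en-9-one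
Product: 12 4,4,8,9,10-pentamethyl-trans-decal-7-en-9-ol (9-hydroxy-ent-drim-7-ene; new methyl expected anti to the C10 methyl)
Conditions: MeLi, Et2O, −78 → 0 °C
Reagents that add atoms: methyllithium, [Li]C
Why: 1,2-Addition of the small organolithium to the enone carbonyl, which has no α′ hydrogen, installs C11, and the configuration of the new carbinol carbon is erased in step 8.

**Step 8**
Reactants: 12 9-hydroxy-ent-drim-7-ene
Product: 13 (4aR,8aR)-3,4,4a,8,8-pentamethyl-4a,5,6,7,8,8a-hexahydronaphthalen-2(1H)-one (ent-drim-8-en-7-one)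
Conditions: pyridinium chlorochromate [C5H5NH][CrO3Cl], 4 Å molecular sieves, CH2Cl2, rt
Reagents that add atoms: pyridinium chlorochromate (supplies the C7 oxygen), [O-][Cr](=O)(=O)Cl.c1cc[nH+]cc1
Why: In the Dauben–Babler oxidative transposition the tertiary allylic chromate ester shifts to C7 by a [3,3] rearrangement and is oxidised there, which moves the carbonyl to C7 and the alkene to C8–C9.

**Step 9**
Reactants: 13 ent-drim-8-en-7-one
Product: 15 7-(triethylsilyloxy)-ent-drima-6,8-diene, via lithium C6 enolate 14 (not isolated)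
Conditions: LiN(iPr)2, THF, −78 °C; then Et3SiCl, −78 → 0 °C
Reagents that add atoms: chlorotriethylsilane, CC[Si](Cl)(CC)CC
Why: Kinetic deprotonation of an enone by a lithium amide occurs at the α′ carbon (C6) and not at the γ methyl, and O-silylation traps the cross-conjugated enolate as its silyl dienol ether.

**Step 10**
Reactants: 15 7-(triethylsilyloxy)-ent-drima-6,8-diene
Product: 17 6-(triethylsilyloxy)-ent-drim-8-en-7-one (C6–O anti to the C10 methyl), via silyloxy epoxide 16 (not isolated)
Conditions: mCPBA, CH2Cl2–hexane, −20 → 0 °C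
Reagents that add atoms: 3-chloroperbenzoic acid, O=C(OO)c1cccc(Cl)c1
Why: In this Rubottom oxidation the peracid should epoxidise the electron-rich enol ether bond on the face anti to the axial C4 and C10 methyls, and silyl transfer in the opened epoxide gives the equatorial C6 silyl ether directly, setting C6.

**Step 11**
Reactants: 17 6-(triethylsilyloxy)-ent-drim-8-en-7-one
Product: 19 8-hydroxy-6-(triethylsilyloxy)-ent-drim-9(11)-en-7-one (8-OH anti and 8-methyl syn to the C10 methyl), via potassium dienolate 18 (not isolated)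
Conditions: KN(SiMe3)2, THF, −78 → −20 °C; then 2-(phenylsulfonyl)-3-phenyloxaziridine, −78 °C
Reagents that add atoms: 2-(phenylsulfonyl)-3-phenyloxaziridine, O=S(=O)(c1ccccc1)N1OC1c1ccccc1
Why: Deconjugative α-hydroxylation of an extended enolate: with C6 now tertiary and oxygenated, the base should remove a C11 methyl proton, and the N-sulfonyloxaziridine should attack the dienolate at its α-carbon C8 anti to the axial C10 methyl, which sets C8 and unveils the C9 exocyclic methylene (C6 stays in its favoured equatorial configuration).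

**Step 12**
Reactants: 19 8-hydroxy-6-(triethylsilyloxy)-ent-drim-9(11)-en-7-one
Product: 20 6-(triethylsilyloxy)-ent-drim-9(11)-ene-7,8-diol (7-OH syn to the C10 methyl)
Conditions: NaBH4, CeCl3·7H2O, MeOH, −40 °C
Reagents that add atoms: none
Why: In this Luche-type borohydride reduction hydride should reach C7 along the axial path on the face anti to the axial C8 methyl, giving the equatorial C7 alcohol trans to both flanking oxygens, while the nearly neutral medium should suppress silyl migration.

**Step 13**
Reactants: 20 6-(triethylsilyloxy)-ent-drim-9(11)-ene-7,8-diol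
Product: 21 8-hydroxy-6-(triethylsilyloxy)-ent-drim-9(11)-en-7-yl acetate
Conditions: Ac2O, DMAP (cat.), pyridine, rt
Reagents that add atoms: acetic anhydride, CC(=O)OC(C)=O
Why: DMAP-catalysed acylation should take the only secondary hydroxyl (O7), since O6 is silylated and the tertiary C8 hydroxyl does not react at room temperature.

**Step 14**
Reactants: 22 propargyl alcohol
Product: 25 (Z)-3-iodo-2-methylprop-2-en-1-ol, via bromomagnesium prop-2-yn-1-olate 23 (not isolated), via vinylmagnesium chelate 24 (not isolated)
Conditions: MeMgBr, CuI (cat.), THF/Et2O, −10 °C → rt; then I2, −10 °C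
Reagents that add atoms: methylmagnesium bromide, C[Mg]Br; iodine, II
Why: Copper-catalysed anti-carbomagnesiation of the propargylic alkoxide places methyl on C2 and magnesium on C3 cis to the CH2O group in a five-membered chelate, and iodinolysis with retention gives the (Z)-iodoalkene.

**Step 15**
Reactants: 25 (Z)-3-iodo-2-methylprop-2-en-1-ol
Product: 26 (Z)-3-iodo-2-methylprop-2-enal
Conditions: MnO2, CH2Cl2, rt, dark
Reagents that add atoms: none
Why: Allylic oxidation with MnO2 is neutral and should give the enal without isomerising the (Z)-iodoalkene, which is used at once.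

**Step 16**
Reactants: 26 (Z)-3-iodo-2-methylprop-2-enal
Product: 27 (Z)-1-iodo-2-methylbuta-1,3-diene
Conditions: Ph3PCH3Br, NaN(SiMe3)2, THF, 0 °C; then 26, −78 → 0 °C; product kept as a solution
Reagents that add atoms: methyltriphenylphosphonium bromide, C[P+](c1ccccc1)(c1ccccc1)c1ccccc1.[Br-]
Why: Wittig methylenation of the aldehyde with the non-stabilised ylide forms the terminal vinyl group and does not touch the geometry of the iodoalkene.

**Step 17**
Reactants: 21 8-hydroxy-6-(triethylsilyloxy)-ent-drim-9(11)-en-7-yl acetate; 27 (Z)-1-iodo-2-methylbuta-1,3-diene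
Product: 29 6-O-triethylsilyl ether of the target, via B-alkyl-9-BBN adduct 28 (not isolated)
Conditions: 9-BBN (excess), THF, rt → 60 °C; then H2O; 27, PdCl2(dppf), AsPh3, Cs2CO3, DMF/THF/H2O, rt
Reagents that add atoms: none
Why: Hydroboration with 9-BBN should place boron on the terminal C11 and hydrogen on C9 from the face anti to the flanking axial C8 and C10 methyls (setting C9 with the chain equatorial and syn to the C10 methyl), and the B-alkyl Suzuki–Miyaura coupling then joins C11 to C12 with retention of the (Z)-iodoalkene geometry.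

**Step 18**
Reactants: 29 6-O-triethylsilyl ether of the target
Product: 30 (5R,6S,7R,8R,9S,10R,12Z)-6,8-dihydroxylabda-12,14-dien-7-yl acetate (CNP0225877.2)
Conditions: HF·pyridine, pyridine, THF, 0 °C
Reagents that add atoms: none
Why: Buffered fluoride cleavage of the triethylsilyl ether should free O6 without moving the acetate and without acid-promoted addition of the C8 hydroxyl to the diene.

**Compound list**
1 | 3-(trimethylsilyl)prop-2-yn-1-ol | C[Si](C)(C)C#CCO | starting material
2 | (Z)-3-(trimethylsilyl)prop-2-en-1-ol | C[Si](C)(C)/C=C\CO | intermediate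
3 | (Z)-3-bromo-1-(trimethylsilyl)prop-1-ene | C[Si](C)(C)/C=C\CBr | intermediate
4 | (S)-(+)-carvone | CC1=CC[C@@H](CC1=O)C(C)=C | starting material
5 | iodomethane | CI | starting material
6 | lithium enolate of carvone (C1=C6 enolate) | [Li+].CC1=CC[C@@H](C=C1[O-])C(C)=C | intermediate (not isolated)
7 | (5S)-6-methylcarvone, C6 epimer mixture | CC1=CC[C@H](C(C)=C)C(C)C1=O | intermediate
8 | lithium enolate of 6-methylcarvone | [Li+].CC1=CC[C@H](C(C)=C)C(C)=C1[O-] | intermediate (not isolated)
9 | (5R,6R)-2,6-dimethyl-5-(prop-1-en-2-yl)-6-[(2Z)-3-(trimethylsilyl)prop-2-en-1-yl]cyclohex-2-en-1-one (chain trans to isopropenyl) | O=C1C(C)=CC[C@H](C(C)=C)[C@@]1(C)C/C=C\[Si](C)(C)C | intermediate (key-step precursor)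
10 | (4aR,8aR)-2,5,5,8a-tetramethyl-4a,5,8,8a-tetrahydronaphthalen-1(4H)-one | O=C1C(C)=CC[C@@H]2C(C)(C)C=CC[C@]21C | intermediate (key-step product)
11 | (4aR,8aR)-2,5,5,8a-tetramethyl-4a,5,6,7,8,8a-hexahydronaphthalen-1(4H)-one | O=C1C(C)=CC[C@@H]2C(C)(C)CCC[C@]21C | intermediate
12 | 9-hydroxy-ent-drim-7-ene (C9 methyl anti to the C10 methyl expected) | C[C@@]1(O)C(C)=CC[C@@H]2C(C)(C)CCC[C@]21C | intermediate
13 | ent-drim-8-en-7-one | CC1=C(C)C(=O)C[C@@H]2C(C)(C)CCC[C@]21C | intermediate
14 | lithium C6 enolate of 13 | [Li+].CC1=C(C)C([O-])=C[C@@H]2C(C)(C)CCC[C@]21C | intermediate (not isolated)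
15 | 7-(triethylsilyloxy)-ent-drima-6,8-diene | CC1=C(C)C(O[Si](CC)(CC)CC)=C[C@@H]2C(C)(C)CCC[C@]21C | intermediate
16 | 6,7-epoxy-7-(triethylsilyloxy)-ent-drim-8-ene (epoxide anti to the C10 methyl) | CC1=C(C)[C@@]3(O[Si](CC)(CC)CC)O[C@H]3[C@@H]2C(C)(C)CCC[C@]21C | intermediate (not isolated)
17 | 6-(triethylsilyloxy)-ent-drim-8-en-7-one | CC1=C(C)C(=O)[C@@H](O[Si](CC)(CC)CC)[C@@H]2C(C)(C)CCC[C@]21C | intermediate
18 | potassium 7,9(11)-dienolate of 17 | [K+].C=C1C(C)=C([O-])[C@@H](O[Si](CC)(CC)CC)[C@@H]2C(C)(C)CCC[C@]21C | intermediate (not isolated)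
19 | 8-hydroxy-6-(triethylsilyloxy)-ent-drim-9(11)-en-7-one | C=C1[C@@](C)(O)C(=O)[C@@H](O[Si](CC)(CC)CC)[C@@H]2C(C)(C)CCC[C@]21C | intermediate
20 | 6-(triethylsilyloxy)-ent-drim-9(11)-ene-7,8-diol | C=C1[C@@](C)(O)[C@H](O)[C@@H](O[Si](CC)(CC)CC)[C@@H]2C(C)(C)CCC[C@]21C | intermediate
21 | 8-hydroxy-6-(triethylsilyloxy)-ent-drim-9(11)-en-7-yl acetate | C=C1[C@@](C)(O)[C@H](OC(C)=O)[C@@H](O[Si](CC)(CC)CC)[C@@H]2C(C)(C)CCC[C@]21C | intermediate
22 | propargyl alcohol | C#CCO | starting material
23 | bromomagnesium prop-2-yn-1-olate | C#CCO[Mg]Br | intermediate (not isolated)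
24 | (Z)-vinylmagnesium chelate (Mg cis to CH2O) | Br[Mg]/C=C(C)\CO[Mg]Br | intermediate (not isolated)
25 | (Z)-3-iodo-2-methylprop-2-en-1-ol | I/C=C(C)\CO | intermediate
26 | (Z)-3-iodo-2-methylprop-2-enal | I/C=C(C)\C=O | intermediate
27 | (Z)-1-iodo-2-methylbuta-1,3-diene | I/C=C(C)\C=C | intermediate
28 | B-(C11-alkyl)-9-borabicyclo[3.3.1]nonane from 21 | C(B1C2CCCC1CCC2)[C@@H]1[C@@](C)(O)[C@H](OC(C)=O)[C@@H](O[Si](CC)(CC)CC)[C@@H]2C(C)(C)CCC[C@]21C | intermediate (not isolated)
29 | 6-O-triethylsilyl ether of the target | C=C/C(C)=C\C[C@@H]1[C@@](C)(O)[C@H](OC(C)=O)[C@@H](O[Si](CC)(CC)CC)[C@@H]2C(C)(C)CCC[C@]21C | intermediate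
30 | (5R,6S,7R,8R,9S,10R,12Z)-6,8-dihydroxylabda-12,14-dien-7-yl acetate | C=C/C(C)=C\C[C@@H]1[C@@](C)(O)[C@H](OC(C)=O)[C@@H](O)[C@@H]2C(C)(C)CCC[C@]21C | target

**Step count.** Total: 18 steps. Longest linear sequence: 14 steps (steps 1, 2, 4–13, 17, 18, counted from 1); 13 steps from carvone.

**Steps most likely to fail**

Step 5. The acid may remove silicon from the vinylsilane before ring closure, or the C4 cation may lose the C5 proton or undergo hydride shift, which would erode the C5 configuration or give uncyclised isomers. The fallback generates the cation by Lewis-acid ionisation of a halide at low temperature. Setting out from 9, anhydrous HCl (Et2O/CH2Cl2, −40 °C) should add to the isopropenyl group in the Markovnikov sense to give the tertiary chloride (5S,6R)-5-(2-chloropropan-2-yl)-2,6-dimethyl-6-[(2Z)-3-(trimethylsilyl)prop-2-en-1-yl]cyclohex-2-en-1-one F1. TiCl4 (CH2Cl2, −78 °C) should then abstract chloride, and the same ipso cyclisation brings the route back at 10.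

Step 11. Deprotonation may occur at C6 instead of C11, the oxidant may attack the C11 terminus of the dienolate, or attack at C8 may be poorly face-selective. The fallback makes the C8 carbinol by a singlet-oxygen ene reaction. Setting out from 17, Luche reduction (NaBH4, CeCl3·7H2O, MeOH, −40 °C) should give the allylic alcohol 6-(triethylsilyloxy)-ent-drim-8-en-7-ol F2 (hydroxyl syn to the C10 methyl). Ac2O, DMAP and pyridine then give its acetate 6-(triethylsilyloxy)-ent-drim-8-en-7-yl acetate F3. Schenck photooxygenation (O2, hν, tetraphenylporphyrin, CH2Cl2) should take a hydrogen from C11, the methyl geminal to the bulky C10, and bond oxygen to C8 anti to the C10 methyl, giving the C8 hydroperoxide of 21 F4. PPh3 reduces it, and the route is rejoined at 21 (steps 11–13 are replaced).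

Step 17. Hydroboration by the bulky borane may be slow at an alkene flanked by two fully substituted carbons, and transmetalation of the β-branched alkylborane may lag behind side reactions of the diene. The fallback replaces the borane coupling by an organozinc coupling. Setting out from 21, BH3·SMe2 (THF, 0 °C) should give the C11 alkylborane F5, which NaBO3·4H2O oxidises to the C11 primary alcohol F6. I2, PPh3 and imidazole give the C11 iodide F7, and zinc insertion (Zn, LiCl, THF) gives the C11 alkylzinc iodide F8. Negishi coupling with 27 (Pd(PPh3)4, THF, rt) brings the route back at 29.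

**Further compounds**
F1 | step 5 | (5S,6R)-5-(2-chloropropan-2-yl)-2,6-dimethyl-6-[(2Z)-3-(trimethylsilyl)prop-2-en-1-yl]cyclohex-2-en-1-one | O=C1C(C)=CC[C@H](C(C)(C)Cl)[C@@]1(C)C/C=C\[Si](C)(C)C
F2 | step 11 | 6-(triethylsilyloxy)-ent-drim-8-en-7-ol | CC1=C(C)[C@H](O)[C@@H](O[Si](CC)(CC)CC)[C@@H]2C(C)(C)CCC[C@]21C
F3 | step 11 | 6-(triethylsilyloxy)-ent-drim-8-en-7-yl acetate | CC1=C(C)[C@H](OC(C)=O)[C@@H](O[Si](CC)(CC)CC)[C@@H]2C(C)(C)CCC[C@]21C
F4 | step 11 | 8-hydroperoxy-6-(triethylsilyloxy)-ent-drim-9(11)-en-7-yl acetate | C=C1[C@@](C)(OO)[C@H](OC(C)=O)[C@@H](O[Si](CC)(CC)CC)[C@@H]2C(C)(C)CCC[C@]21C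
F5 | step 17 | C11 alkylborane from 21 | BC[C@@H]1[C@@](C)(O)[C@H](OC(C)=O)[C@@H](O[Si](CC)(CC)CC)[C@@H]2C(C)(C)CCC[C@]21C
F6 | step 17 | 8,11-dihydroxy-6-(triethylsilyloxy)-ent-driman-7-yl acetate | OC[C@@H]1[C@@](C)(O)[C@H](OC(C)=O)[C@@H](O[Si](CC)(CC)CC)[C@@H]2C(C)(C)CCC[C@]21C
F7 | step 17 | 8-hydroxy-11-iodo-6-(triethylsilyloxy)-ent-driman-7-yl acetate | IC[C@@H]1[C@@](C)(O)[C@H](OC(C)=O)[C@@H](O[Si](CC)(CC)CC)[C@@H]2C(C)(C)CCC[C@]21C
F8 | step 17 | C11 alkylzinc iodide from F7 | I[Zn]C[C@@H]1[C@@](C)(O)[C@H](OC(C)=O)[C@@H](O[Si](CC)(CC)CC)[C@@H]2C(C)(C)CCC[C@]21C
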